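The initiator left over at the end of eta and of gamma, 77.7% of its charge by first-order decay over 1.5 min, begins no chain, so the length asked for can be had by counting what did turn over.

- eta: free monomer 0.50 mM; protic impurity 0.0500 mM; initiator 0.5 mol%; time 1.5 min
- gamma: free monomer 0.50 mM; protic impurity 0.0500 mM; initiator 0.25 mol%; time 1.5 min

    initiator → 2 initiating radical (k1 = 0.0028 s⁻¹)
    free monomer + initiating radical → growing radical + monomer in chains (k2 = 1.2 × 10⁷ M⁻¹ s⁻¹)
    free monomer + growing radical → monomer in chains + growing radical, rate k3*[growing radical]*[free monomer] (k3 = 4.5 × 10⁵ M⁻¹ s⁻¹)
    2 growing radical → dead chain (k4 = 1 × 10⁶ M⁻¹ s⁻¹)
    protic impurity + free monomer → quenched substrate (k5 = 250 M⁻¹ s⁻¹)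

* which of the two ends with the longer chains by the average number of monomer units in a chain (living and dead chains, two that joined counted as one) ("neither" if they lie within 10%) (eta / gamma / neither)
* average number of monomer units in a chain (living and dead chains, two that joined counted as one) at the end, eta
* average number of monomer units in a chain (living and dead chains, two that joined counted as one) at the end, gamma

- a step written with two of one species runs at k times the square of its concentration and takes two of it each time
- the average divides the monomer in chains by the number of chains, living and dead together; two radicals that join make one chain
- run time (eta): 1.5 min

*How many chains stand in eta at the end, per free monomer charged?* Each initiator that turns over gives two radicals, and two radicals that join make one chain, so it is worth one chain once they have joined, while each growing radical not yet joined adds half a chain to that count. Growing radicals stand where their making matches their joining, at 0.0148% of the free monomer charged in eta and 0.0104% in gamma. I call the chain share the chains per free monomer charged, which is the turned-over part of the initiator times its loading plus half the growing radicals, and in eta it is 0.119%, about twice the 0.0609% of gamma.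

*And the monomer in chains?* In eta the half-life of the protic impurity by its step alone, with free monomer as charged, 0.092 min, is shorter than the 0.307 min of free monomer in its pseudo-first-order decay under the radicals at the charged initiator, so I first take off the impurity's 10.0% of the charge. The radicals, weakening as the initiator decays, then give 3.18 e-foldings in eta and 2.25 in gamma, which puts 86.3% and 80.5% of the charge in chains.

*Where is that weakest?* In the order of events, since those two half-lives stand a factor of 3.34 apart and free monomer is already falling while the impurity works, so these fractions are rough, though the chain share does not rest on them.

My count is 726 units for eta and 1320 for gamma, which makes gamma longer.

The forecast says gamma, with 725 for eta and 1300 for gamma, on the ground that “gamma makes roughly half the chains”.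

The simulation gives gamma, with 726 for eta and 1300 for gamma. In eta the quenching step reached the midpoint of its turnover up to the end by 0.0935 min, with 23.0% of the free monomer reacted as late as 0.150 min, and chain growth reached its own midpoint at 0.348 min. Growth in eta then ran on, with quenched substrate at 9.44% of the charge at 0.750 min and 9.68% at 1.50 min, as free monomer fell to 4.04%. The growing radicals and dead chains of eta at that end come to 0.119% of the charge, against a chain share of 0.119%.

In the neighbour, eta's recipe at 0.20 mM of free monomer with 0.250 equiv of protic impurity, the held loading keeps the initiator's part of the share, and the growing radicals, a larger fraction of this smaller charge, lift it to 0.123%, so 65.0% in chains gives 528 units. The simulation gives 558, with 68.7% in chains and 17% of the impurity still there.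

The numbers of this flask belong to no real substance; the flask was simulated.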